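**Retrosynthetic overview**
1. Last ring: the 15,16-dihydrofuran is closed by oxidative O16→C15 cyclisation of a 9,13-epoxy-labd-14-en-16-ol (the C16-oxygenated form of the biogenetic 9,13-epoxy-labd-14-ene).
2. First heterocycle: the 9,13-oxolane comes from capture of a C13 allyl-cation equivalent (Pd π-allyl from a 13,16-carbonate) by the 9α-OH; C13 is set there by the ligand.
3. Ring B (7-one, 8β-OAc, 9α-OH) comes from an 8α,9α-epoxy-7-one through an acetyl 1,2-shift of its C6 enol acetate; the enone comes from a Δ8 alkene.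
4. The side chain is grown from a C13 methyl ketone (C16 hydroxylation, vinyl addition); the trans-decalin with C5 and C10 is taken from sclareol.
5. Ring order: decalin (chiral pool, not built) → oxolane (O9–C13) → dihydrofuran (O16–C15).

Assumption: the presumed biosynthesis is taken as capture of a C13 allyl cation by the 9α-hydroxyl of a peregrinol-type labdane, then C16 oxygenation and O16→C15 oxidative closure, with C7/C8 oxygenation as tailoring; labdane numbering is used, and the target is (5S,8R,9S,10S,13R).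

**Step 1**
Reactants: 1 (−)-sclareol
Product: 2 8α-hydroxy-14,15-dinorlabdan-13-one
Conditions: KMnO4, MgSO4, acetone–H2O, 0 °C → rt
Reagents that add atoms: none
Why: Permanganate cleaves the vinyl group and decarboxylates the resulting α-hydroxy acid (oxidative cleavage of a tertiary vinyl carbinol to a methyl ketone), leaving the 8-OH and C5/C9/C10 untouched.

**Step 2**
Reactants: 2 8α-hydroxy-14,15-dinorlabdan-13-one
Product: 3 14,15-dinorlabd-8-en-13-one
Conditions: I2 (5 mol %), toluene, reflux
Reagents that add atoms: none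
Why: Acid-catalysed E1 dehydration of the tertiary 8-ol under equilibrating conditions funnels to the tetrasubstituted Δ8(9) alkene (Zaitsev, thermodynamic control), deliberately erasing C8 and C9, which are rebuilt in steps 6 and 7.

**Step 3**
Reactants: 3 14,15-dinorlabd-8-en-13-one
Product: 5 16-hydroxy-14,15-dinorlabd-8-en-13-one, via potassium enolate 4 (not isolated)
Conditions: KHMDS, THF, −78 °C; then trans-2-(phenylsulfonyl)-3-phenyloxaziridine, −78 °C; H2O work-up
Reagents that add atoms: trans-2-(phenylsulfonyl)-3-phenyloxaziridine, O=S(=O)(c1ccccc1)N1OC1c1ccccc1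
Why: The bulky amide base removes the less hindered methyl proton (kinetic enolate) and the N-sulfonyloxaziridine transfers oxygen to the enolate carbon (Davis α-hydroxylation); no stereocentre is formed.

**Step 4**
Reactants: 5 16-hydroxy-14,15-dinorlabd-8-en-13-one; 6 vinylmagnesium bromide
Product: 8 (13RS)-labda-8,14-diene-13,16-diyl carbonate, via bis(bromomagnesium) diolate 7 (not isolated)
Conditions: 6 (2.2 equiv), THF, −78 → 0 °C; then CDI, 0 → 40 °C
Reagents that add atoms: 1,1'-carbonyldiimidazole, O=C(n1ccnc1)n1ccnc1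
Why: Chelation-assisted Grignard 1,2-addition to the α-alkoxido ketone and carbonylation of the 1,2-diolate give the vinyl ethylene carbonate; C13 is formed as a roughly 1:1 mixture on purpose, because step 8 is stereoconvergent.

**Step 5**
Reactants: 8 (13RS)-labda-8,14-diene-13,16-diyl carbonate
Product: 9 (13RS)-7-oxolabda-8,14-diene-13,16-diyl carbonate
Conditions: CrO3, 3,5-dimethylpyrazole, CH2Cl2, −20 °C
Reagents that add atoms: chromium trioxide, O=[Cr](=O)=O
Why: Chromium(VI)–3,5-dimethylpyrazole allylic oxidation converts the ring CH2 next to the tetrasubstituted alkene into the enone, C7 being preferred over the C11 methylene shielded by C1 and the C10 methyl; no stereocentre is formed.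

**Step 6**
Reactants: 9 (13RS)-7-oxolabda-8,14-diene-13,16-diyl carbonate
Product: 10 (13RS)-8α,9α-epoxy-7-oxolabd-14-ene-13,16-diyl carbonate
Conditions: t-BuOOH (decane), DBU, CH2Cl2, 0 °C → rt
Reagents that add atoms: tert-butyl hydroperoxide, CC(C)(C)OO
Why: Weitz–Scheffer nucleophilic epoxidation, in which the peroxide anion adds axially to C9 from the α-face (anti to the C10 β-methyl) and the enolate closes on the same face, so C9 receives its α-oxygen.

**Step 7**
Reactants: 10 (13RS)-8α,9α-epoxy-7-oxolabd-14-ene-13,16-diyl carbonate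
Product: 13 (13RS)-8β-acetoxy-9α-hydroxy-7-oxolabd-14-ene-13,16-diyl carbonate, via lithium enolate 11 (not isolated), via enol acetate 12 (not isolated)
Conditions: LiHMDS, THF, −78 °C; Ac2O, −78 → 0 °C; then 1 M aq. HCl, THF, 0 °C → rt
Reagents that add atoms: acetic anhydride, CC(=O)OC(C)=O; water, O
Why: Proposed new method: C6 is the only enolisable position of 10, so O-acetylation gives a 2-acetoxy vinyl oxirane in which, on protonation, the allylic C8–O bond opens with anchimeric attack of the ester carbonyl from the β-face (anti to the leaving α-oxygen, hence inversion at C8 to 8β-O) while the C9–O bond is kept (9α-OH), and hydrolytic acyl transfer releases the enol oxygen as the C7 ketone and leaves the acetyl group on the new 8β-oxygen; the closest known chemistry is neighbouring acyloxy participation in epoxide opening (Prévost–Woodward type) and the acyl-shift rearrangement of enol ester epoxides.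

**Step 8**
Reactants: 13 (13RS)-8β-acetoxy-9α-hydroxy-7-oxolabd-14-ene-13,16-diyl carbonate
Product: 14 (13R)-8β-acetoxy-9α,13-epoxy-16-hydroxylabd-14-en-7-one
Conditions: Pd2(dba)3·CHCl3 (2.5 mol %), DACH-phenyl Trost ligand (7.5 mol %, whichever enantiomer leads to 13R), BEt3 (10 mol %), CH2Cl2, rt
Reagents that add atoms: none
Why: Proposed new method: Pd(0) ionises the tertiary allylic carbonate with loss of CO2 to a zwitterionic π-allyl (the flask counterpart of the C13 allyl cation), both C13 epimers interconvert by η3–η1–η3 at the unsubstituted C15 terminus, and the boron-bridged 9α-OH closes 5-exo on the substituted terminus inside the chiral ligand pocket, so C13 is set as R by the catalyst (the antipodal ligand would give the epimer, and the sense of induction for this intramolecular case must be confirmed on the first run); the closest known chemistry is the Pd-catalysed dynamic kinetic asymmetric addition of alcohols to 2-substituted vinyl oxiranes and vinyl ethylene carbonates giving tertiary allylic ethers.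

**Step 9**
Reactants: 14 (13R)-8β-acetoxy-9α,13-epoxy-16-hydroxylabd-14-en-7-one
Product: 15 (13R)-8β-acetoxy-9α,13;15,16-diepoxylabd-14-en-7-one
Conditions: Pd(OAc)2 (10 mol %), NaOAc, 3 Å MS, DMSO, O2 (1 atm), 35 °C
Reagents that add atoms: none
Why: Proposed new method: hydroxyl-directed 5-endo (anti-Markovnikov) oxypalladation of the vinyl group puts Pd on C14, and because C13 is quaternary β-hydride elimination can only use a C15–H, giving the C14=C15 enol ether under buffered, non-acidic conditions that leave C13 untouched; the closest known chemistry is the Wacker-type aerobic oxidative cyclisation of alkenols and the Pd(II) conversion of homoallylic alcohols into γ-lactols.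

**Compound list**
1 | (−)-sclareol, (13R)-labd-14-ene-8α,13-diol | C[C@@]1(O)CC[C@H]2C(C)(C)CCC[C@]2(C)[C@H]1CC[C@@](C)(O)C=C | starting material
2 | 8α-hydroxy-14,15-dinorlabdan-13-one | C[C@@]1(O)CC[C@H]2C(C)(C)CCC[C@]2(C)[C@H]1CCC(C)=O | intermediate
3 | 14,15-dinorlabd-8-en-13-one | CC1=C(CCC(C)=O)[C@@]2(C)CCCC(C)(C)[C@@H]2CC1 | intermediate
4 | potassium C13(16)-enolate of 3 (not isolated) | CC1=C(CCC(=C)[O-])[C@@]2(C)CCCC(C)(C)[C@@H]2CC1.[K+] | intermediate
5 | 16-hydroxy-14,15-dinorlabd-8-en-13-one | CC1=C(CCC(=O)CO)[C@@]2(C)CCCC(C)(C)[C@@H]2CC1 | intermediate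
6 | vinylmagnesium bromide | C=C[Mg]Br | starting material
7 | bis(bromomagnesium) (13RS)-labda-8,14-diene-13,16-diolate (not isolated) | CC1=C(CCC(C=C)(CO[Mg]Br)O[Mg]Br)[C@@]2(C)CCCC(C)(C)[C@@H]2CC1 | intermediate
8 | (13RS)-labda-8,14-diene-13,16-diyl carbonate (4-vinyl-1,3-dioxolan-2-one at C13/C16; about 1:1 at C13) | CC1=C(CCC2(C=C)COC(=O)O2)[C@@]3(C)CCCC(C)(C)[C@@H]3CC1 | intermediate
9 | (13RS)-7-oxolabda-8,14-diene-13,16-diyl carbonate | CC1=C(CCC2(C=C)COC(=O)O2)[C@@]3(C)CCCC(C)(C)[C@@H]3CC1=O | intermediate
10 | (13RS)-8α,9α-epoxy-7-oxolabd-14-ene-13,16-diyl carbonate | C[C@@]12C(=O)C[C@H]3C(C)(C)CCC[C@]3(C)[C@]1(CCC1(C=C)COC(=O)O1)O2 | intermediate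
11 | lithium 6-en-7-olate of 10 (not isolated) | C[C@@]12C([O-])=C[C@H]3C(C)(C)CCC[C@]3(C)[C@]1(CCC1(C=C)COC(=O)O1)O2.[Li+] | intermediate
12 | (13RS)-7-acetoxy-8α,9α-epoxylabda-6,14-diene-13,16-diyl carbonate (not isolated) | C[C@@]12C(OC(C)=O)=C[C@H]3C(C)(C)CCC[C@]3(C)[C@]1(CCC1(C=C)COC(=O)O1)O2 | intermediate
13 | (13RS)-8β-acetoxy-9α-hydroxy-7-oxolabd-14-ene-13,16-diyl carbonate | CC(=O)O[C@@]1(C)C(=O)C[C@H]2C(C)(C)CCC[C@]2(C)[C@@]1(O)CCC1(C=C)COC(=O)O1 | intermediate
14 | (13R)-8β-acetoxy-9α,13-epoxy-16-hydroxylabd-14-en-7-one | CC(=O)O[C@@]1(C)C(=O)C[C@H]2C(C)(C)CCC[C@]2(C)[C@@]12CC[C@](CO)(C=C)O2 | intermediate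
15 | (13R)-8β-acetoxy-9α,13;15,16-diepoxylabd-14-en-7-one (CNP0165143.1) | CC(=O)O[C@@]1(C)C(=O)C[C@H]2C(C)(C)CCC[C@]2(C)[C@@]12CC[C@]1(C=COC1)O2 | target

**Totals**
Total step count: 9. Longest linear sequence: 9 steps (1 → 15); 6 is bought.

**Steps most likely to fail, with fallbacks**

Step 8 is the most likely to fail. The hindered tertiary 9α-OH may not engage the π-allyl, which would then collapse to the vinyl oxirane or a diene, and the 9-alkoxide could open ring B by retro-aldol. The fallback sets out from 13 and comes back at 14, replacing π-allyl capture by Brønsted-acid epoxide opening. Compound 13 is decarboxylated with an achiral Pd(0)/dppe catalyst under a nitrogen sweep to the vinyl oxirane (13RS)-8β-acetoxy-13,16-epoxy-9α-hydroxylabd-14-en-7-one F5. Catalytic CSA in CH2Cl2 at −40 °C then lets the 9α-OH open the protonated oxirane 5-exo at the allylic tertiary C13. This variant has no catalyst control, so 14 must be separated by chromatography from its epimer (13S)-8β-acetoxy-9α,13-epoxy-16-hydroxylabd-14-en-7-one F6.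

Step 7 is the second risk. The acetoxy group could close on C6 instead of C8, water could add SN2′ at C6, or the enol acetate could simply hydrolyse back to 10. The fallback sets out from 9 and comes back at 13, using the saturated, classical neighbouring-group sequence. Luche reduction (NaBH4, CeCl3, MeOH, −78 °C) gives the equatorial allylic alcohol (13RS)-7β-hydroxylabda-8,14-diene-13,16-diyl carbonate F1. Ac2O/DMAP gives (13RS)-7β-acetoxylabda-8,14-diene-13,16-diyl carbonate F2. Buffered mCPBA epoxidises the Δ8 bond from the α-face to (13RS)-7β-acetoxy-8α,9α-epoxylabd-14-ene-13,16-diyl carbonate F3. Aqueous HClO4 in THF opens the oxirane at C8 with participation of the 7β-acetate (axial ester, equatorial alcohol on hydrolysis) to (13RS)-8β-acetoxy-7β,9α-dihydroxylabd-14-ene-13,16-diyl carbonate F4. Dess–Martin oxidation of the secondary 7β-OH then returns 13.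

Step 9 is the third risk. The 5-endo oxypalladation may be slow, Pd/DMSO/O2 may oxidise the primary alcohol instead, and any acid would aromatise the product to the furan. The fallback sets out from 14 and comes back at 15, building the enol ether by metathesis instead of oxypalladation. Pd(OAc)2/4,7-diphenylphenanthroline-catalysed transfer vinylation of the 16-OH in ethyl vinyl ether gives (13R)-8β-acetoxy-9α,13-epoxy-16-(vinyloxy)labd-14-en-7-one F7. Ring-closing metathesis (Grubbs II, toluene, 60 °C) then closes the 2,3-dihydrofuran with loss of ethene.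

**Further compounds**
F1 | step 7 | (13RS)-7β-hydroxylabda-8,14-diene-13,16-diyl carbonate | CC1=C(CCC2(C=C)COC(=O)O2)[C@@]3(C)CCCC(C)(C)[C@@H]3C[C@@H]1O
F2 | step 7 | (13RS)-7β-acetoxylabda-8,14-diene-13,16-diyl carbonate | CC1=C(CCC2(C=C)COC(=O)O2)[C@@]3(C)CCCC(C)(C)[C@@H]3C[C@@H]1OC(C)=O
F3 | step 7 | (13RS)-7β-acetoxy-8α,9α-epoxylabd-14-ene-13,16-diyl carbonate | C[C@@]12[C@@H](OC(C)=O)C[C@H]3C(C)(C)CCC[C@]3(C)[C@]1(CCC1(C=C)COC(=O)O1)O2
F4 | step 7 | (13RS)-8β-acetoxy-7β,9α-dihydroxylabd-14-ene-13,16-diyl carbonate | CC(=O)O[C@@]1(C)[C@@H](O)C[C@H]2C(C)(C)CCC[C@]2(C)[C@@]1(O)CCC1(C=C)COC(=O)O1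
F5 | step 8 | (13RS)-8β-acetoxy-13,16-epoxy-9α-hydroxylabd-14-en-7-one | CC(=O)O[C@@]1(C)C(=O)C[C@H]2C(C)(C)CCC[C@]2(C)[C@@]1(O)CCC1(C=C)CO1
F6 | step 8 | (13S)-8β-acetoxy-9α,13-epoxy-16-hydroxylabd-14-en-7-one | CC(=O)O[C@@]1(C)C(=O)C[C@H]2C(C)(C)CCC[C@]2(C)[C@@]12CC[C@@](CO)(C=C)O2
F7 | step 9 | (13R)-8β-acetoxy-9α,13-epoxy-16-(vinyloxy)labd-14-en-7-one | CC(=O)O[C@@]1(C)C(=O)C[C@H]2C(C)(C)CCC[C@]2(C)[C@@]12CC[C@](COC=C)(C=C)O2
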